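(The data come from a simulation from invented constants, noise included.)

The leftover struck me first: at 5.00 h the theta run still held 57.0 % of its substrates, yet its readings had stopped rising.

| flask | left-handed substrate | right-handed substrate | partner | free catalyst | remark | time |
|---|---|---|---|---|---|---|
| theta | 0.12 M | 0.12 M | 0.625 M | 2.5 mM | run made earlier |  |
| beta | 0.50 M | 0.50 M | 0.625 M | 2.5 mM | run made earlier |  |
| eta | 0.25 M | 0.25 M | 0.625 M | 5 mM | run made earlier |  |
| flask | 0.25 M | 0.25 M | 0.625 M | 2.5 mM |  | 6.0 h |

- theta (time / h: left-handed product / %, right-handed product / %): 0.833: 24, 12; 1.50: 25, 16; 2.50: 28, 16; 3.00: 28, 14; 4.00: 25, 20; 5.00: 27, 16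
- beta (time / h: left-handed product / %, right-handed product / %): 0.333: 14, 8; 1.00: 20, 16; 1.50: 24, 13; 2.50: 25, 16; 4.00: 24, 18; 5.00: 30, 18
- eta (time / h: left-handed product / %, right-handed product / %): 0.417: 26, 17; 1.33: 39, 23; 2.00: 39, 25; 3.00: 41, 28; 5.00: 42, 27

(each reading ± 1.5 percentage points)

- free catalyst is single-handed; left-handed substrate and right-handed substrate are mirror images of each other, charged as a racemate, each of them at the stated concentration
- what was read earlier has a scatter of 1.5 percentage points, one standard deviation
- an excess is the difference of the two amounts in percent of their sum
- an excess is below zero if the other one leads

1. left-handed product and right-handed product together, in percent of the left-handed substrate and right-handed substrate charged together, at 6.0 h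
2. excess of left-handed product over right-handed product in the product at 6.0 h
3. whether the exchange between left-handed substrate and right-handed substrate keeps pace with the reaction: how far the product's excess at 6.0 h gets from its value without exchange to its value with instant exchange (above 80 % keeps pace, below 20 % hardly takes part, else lags behind)

I followed the eta run in slow motion. In the first instants, product came quickly: 43.0 % by 0.417 h, with left-handed product ahead of right-handed product, at 26 % against 17 %. An exchange between the substrates (racemization) acts as soon as the two differ, by refilling the left-handed substrate. In the middle the pace fell, with 62.0 % at 1.33 h. At the end the eta run stood at 69.0 % at both 3.00 h and 5.00 h, with substrate still there.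

Why did it stop? The theta and beta runs, with equal catalyst, ended at 43.0 % and 48.0 % of their charge, although they had made 0.103 M and 0.480 M of product. So I followed one substrate molecule. At each moment it is either taken by the catalyst or it waits, and its chance does not appear to depend on how many neighbours it has. I read the stop as the end of the catalyst's working life, so a molecule's chance of surviving should fall exponentially with the catalyst charged. The eta run, with twice the catalyst of the theta run, has a logarithm of charged over left that is twice as large.

From the eta run I read 0.234 mM⁻¹ for what I call the reach: the natural logarithm of substrate charged over substrate left at the stop, per mM of catalyst charged, with partner charged at 0.625 M. For the flask, with 2.5 mM, my reckoning gives 44.3 % of product, well before 6.0 h.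

The forecast gave 44 % and an excess of 23 %, and for the exchange keeps pace: “So exchange seems to keep pace”.

The flask gave 43.9 % and an excess of 23.7 %, but the exchange lags behind, getting 66 % of the way from the excess without exchange to that with instant exchange.

    partner + free catalyst + left-handed substrate → free catalyst + left-handed product (k = 17.0 M⁻² min⁻¹)
    partner + free catalyst + right-handed substrate → free catalyst + right-handed product (k = 10.0 M⁻² min⁻¹)
    left-handed substrate ⇌ right-handed substrate (k = 0.0330 min⁻¹)
    partner + free catalyst → spent catalyst (k = 0.0580 M⁻¹ min⁻¹)
    partner → decomposition product (k = 2.00 × 10⁻⁵ min⁻¹)

The forward exchange alone had a half-life of 0.35 h, while 31.8 % of product already stood in the flask at 0.600 h. The reach leaves 55.7 % of each substrate, and the flask held 56 % of its left-handed substrate charge. For the neighbour charged with 0.010 M of free catalyst, the reach gives 90.4 %, and that flask stood at 89.5 %.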